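**Retrosynthetic overview**
1. Feature: on each resorcinol ring the ketone carbon (C1 or C4 of the butane-1,4-dione chain) sits on ring carbon C1' and a hydroxyl sits on the adjacent C2'. This C/O pair is what one carboxyl group can deliver across the two carbons of an aryne triple bond.
2. Key disconnection: the C1'–C(=O) and C2'–O bonds at both chain ends (four bonds) lead back to meso-2,3-bis(4-methoxybenzyl)succinic acid 4 and two molecules of 3-chloro-5-methoxybenzyne 11. The chlorine (C6' in the product) only steers the addition; it is removed by hydrogenolysis before BBr3 cleaves the four methyl ethers.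
3. Diacid 4: Z-selective homometathesis of estragole 1, then syn bis-benzyloxycarbonylation of Z-alkene 2 (sets C2/C3 as the meso pair), then base-free hydrogenolysis of the benzyl esters.
4. Aryne source 10: ortho-bromination of 2-chloro-4-methoxyphenol 5, O-silylation, bromine–lithium exchange with retro-Brook shift, triflation.
5. Rings: none is built, since all four benzene rings are bought. The only stereochemical task is the meso relationship, set in step 2 and carried through.

Key step: step 7

Assumption: the two stereocentres of the target SMILES have opposite descriptors (2S,3R) in a constitutionally symmetric chain, so the target is the achiral meso diastereomer and only relative configuration must be controlled.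

Remark on the aryne source: 11 can be released from either of two isomeric silyl triflates.
- Compound 10 (silicon on the carbon remote from chlorine) is chosen because its substitution pattern follows unambiguously from ortho-bromination of 5 and a retro-Brook shift.
- 3-Chloro-5-methoxy-2-(trimethylsilyl)phenyl triflate would need a directed lithiation of a 3-chloro-5-methoxyphenyl carbamate, in which three ring C–H positions each lie between two directing groups.

**Step 1**
Reactants: 1 estragole (4-allylanisole), two molecules
Product: 2 (Z)-1,4-bis(4-methoxyphenyl)but-2-ene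
Conditions: C32H41N3O4Ru [cyclometalated Z-selective Grubbs nitrate catalyst, Ru(NO3)(=CH-C6H4-2-O-i-Pr)(adamantyl-chelated N-mesitylimidazolidin-2-ylidene)] (0.5 mol %), THF (3 M), 35 °C, ethylene vented
Reagents that add atoms: none
Why: Z-selective olefin homometathesis, for which allylbenzenes are standard substrates: the C,C-chelating adamantyl carbene enforces a side-bound metallacyclobutane with both benzyl groups pointing away from the N-mesityl group, so the kinetic Z-alkene should form, and venting ethylene and stopping short of full conversion limits Z-to-E erosion and allyl-to-propenyl migration.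

**Step 2**
Reactants: 2 (Z)-1,4-bis(4-methoxyphenyl)but-2-ene
Product: 3 dibenzyl meso-(2R,3S)-2,3-bis(4-methoxybenzyl)succinate
Conditions: CO (4 bar), Pd(O2CCF3)2 (2 mol %), N,N'-bis(2,6-dimethylphenyl)butane-2,3-diimine (2.2 mol %), p-benzoquinone (1.5 equiv), p-TsOH·H2O (2 mol %), BnOH/THF 7:1, 20 °C
Reagents that add atoms: carbon monoxide [C-]#[O+]; benzyl alcohol OCc1ccccc1
Why: Oxidative palladium-catalysed bis-alkoxycarbonylation of a 1,2-disubstituted alkene: a Pd–CO2Bn unit adds syn across the C=C bond, CO inserts into the new Pd–C bond with retention and benzyl alcohol cleaves the acyl–palladium bond, so both carboxyl carbons land on one face of the Z-alkene and the new stereocentres C2 and C3 are set as the meso pair, while CO pressure and the five-membered ester chelate hold back β-hydride elimination and benzoquinone returns zerovalent palladium to divalent palladium.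

**Step 3**
Reactants: 3 dibenzyl meso-2,3-bis(4-methoxybenzyl)succinate
Product: 4 meso-(2R,3S)-2,3-bis(4-methoxybenzyl)succinic acid
Conditions: H2 (1 atm), 10 % Pd/C, EtOAc/EtOH, rt; recrystallisation
Reagents that add atoms: none
Why: Catalytic hydrogenolysis of benzyl esters frees both acids under neutral conditions, so the enolisable α-stereocentres never meet base and keep the meso relationship, the aryl methyl ethers are inert, and recrystallisation should remove any racemic diastereomer that stems from residual E-alkene.

**Step 4**
Reactants: 5 2-chloro-4-methoxyphenol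
Product: 6 2-bromo-6-chloro-4-methoxyphenol
Conditions: NBS (1.0 equiv), MeCN, 0 °C to rt
Reagents that add atoms: N-bromosuccinimide O=C1CCC(=O)N1Br
Why: Electrophilic aromatic bromination directed by the hydroxyl group, the strongest donor on the ring: its para position carries the methoxy group and one ortho position carries chlorine, so C6 is the only hydroxyl-activated site left.

**Step 5**
Reactants: 6 2-bromo-6-chloro-4-methoxyphenol
Product: 7 (2-bromo-6-chloro-4-methoxyphenoxy)trimethylsilane
Conditions: (Me3Si)2NH (0.7 equiv), THF, reflux; evaporation
Reagents that add atoms: hexamethyldisilazane C[Si](C)(C)N[Si](C)(C)C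
Why: O-silylation of a phenol with hexamethyldisilazane gives only ammonia as by-product, so the moisture-sensitive silyl ether can be used after simple evaporation.

**Step 6**
Reactants: 7 (2-bromo-6-chloro-4-methoxyphenoxy)trimethylsilane
Product: 10 2-chloro-4-methoxy-6-(trimethylsilyl)phenyl trifluoromethanesulfonate, via aryllithium 8 (not isolated), via lithium phenoxide 9 (not isolated)
Conditions: n-BuLi (1.1 equiv), THF, −78 °C; then Tf2O (1.2 equiv), −78 °C to rt
Reagents that add atoms: trifluoromethanesulfonic anhydride O=S(=O)(OS(=O)(=O)C(F)(F)F)C(F)(F)F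
Why: Bromine–lithium exchange outruns any attack on chlorine or silicon at −78 °C, aryllithium 8 (lithium meta to chlorine, so no lithium chloride can be eliminated) undergoes the retro-Brook 1,3-shift of silicon from oxygen to carbon driven by formation of phenoxide 9, and triflic anhydride traps 9 on oxygen.

**Step 7**
Reactants: 4 meso-2,3-bis(4-methoxybenzyl)succinic acid; 10 2-chloro-4-methoxy-6-(trimethylsilyl)phenyl trifluoromethanesulfonate (two molecules consumed)
Product: 13 meso-1,4-bis(2-chloro-6-hydroxy-4-methoxyphenyl)-2,3-bis(4-methoxybenzyl)butane-1,4-dione, via 3-chloro-5-methoxybenzyne 11 (not isolated), via mono-insertion keto acid 12 (not isolated)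
Conditions: 10 (3.0 equiv, two portions), CsF (8 equiv), THF, sealed tube, 125 °C; aq. NH4Cl work-up
Reagents that add atoms: none
Why: CsF releases aryne 11 from 10 by desilylation and loss of triflate and also converts 4 into its carboxylate; the carboxylate oxygen adds to the aryne, the resulting aryl anion attacks the carbonyl of its own aryl ester through a four-membered tetrahedral intermediate, and collapse gives the phenoxide of the ortho-hydroxyaryl ketone, first in 12 and then, by the same sequence at the second carboxyl group, in 13. The closest known reaction is the fluoride-induced insertion of arynes into the C–O bond of monocarboxylic acids in hot THF, which also accepts arynes substituted next to the triple bond; its twofold use on a vicinal diacid has not been tried, and this is where the route carries its risk. No ring is closed and no stereocentre is created: C2 and C3 are bystanders, α to a carboxylate before insertion and α to a ketone deactivated by its ortho-phenoxide afterwards, so the meso relationship should be carried through. The step needs O-attack at the aryne carbon remote from chlorine: the inductively withdrawing chlorine distorts the aryne so that this carbon is the more linear and electrophilic one, stabilises the negative charge developing next to itself and shields the near carbon, whereas the methoxy group, meta to the attacked carbon and para to the anionic one, exerts only a weak, slightly opposed bias. It also needs acyl transfer to outrun protonation and chloride loss: the weakly polar solvent, the high temperature and excess CsF (which binds the acid protons as bifluoride) favour the intramolecular transfer, which in ortho-metallated aryl esters is far faster than loss of metal chloride from ortho-chloroaryl anions, and while one end reacts the other is masked as an unreactive carboxylate or a phenoxide-conjugated ketone.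

**Step 8**
Reactants: 13 meso-1,4-bis(2-chloro-6-hydroxy-4-methoxyphenyl)-2,3-bis(4-methoxybenzyl)butane-1,4-dione
Product: 14 meso-1,4-bis(2-hydroxy-4-methoxyphenyl)-2,3-bis(4-methoxybenzyl)butane-1,4-dione
Conditions: H2 (1 atm), 10 % Pd/C, Et3N (3 equiv), MeOH/EtOAc, rt
Reagents that add atoms: none
Why: Heterogeneous palladium-catalysed hydrodechlorination of aryl chlorides is accelerated by triethylamine, which also binds the hydrogen chloride, while the hindered, hydrogen-bonded, electron-rich aryl ketones are reduced much more slowly at one atmosphere and the amine is too weak a base to enolise them.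

**Step 9**
Reactants: 14 meso-1,4-bis(2-hydroxy-4-methoxyphenyl)-2,3-bis(4-methoxybenzyl)butane-1,4-dione
Product: 15 meso-(2R,3S)-1,4-bis(2,4-dihydroxyphenyl)-2,3-bis(4-hydroxybenzyl)butane-1,4-dione (target CNP0406969.1)
Conditions: BBr3 (10 equiv), CH2Cl2, −78 °C to rt; ice-water quench at 0 °C
Reagents that add atoms: none
Why: Lewis-acid cleavage of aryl methyl ethers with BBr3, in which the ortho-hydroxy ketones are first tied up as six-membered boron chelates that occupy both carbonyl oxygens and should hold back Paal–Knorr-type cyclodehydration of the 1,4-diketone, provided the quench is cold and quick.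

**Compound list**
1 | estragole (4-allylanisole) | C=CCc1ccc(OC)cc1 | starting material
2 | (Z)-1,4-bis(4-methoxyphenyl)but-2-ene | COc1ccc(C/C=C\Cc2ccc(OC)cc2)cc1 | intermediate
3 | dibenzyl meso-2,3-bis(4-methoxybenzyl)succinate | O=C(OCc1ccccc1)[C@@H](Cc1ccc(OC)cc1)[C@@H](Cc1ccc(OC)cc1)C(=O)OCc1ccccc1 | intermediate
4 | meso-2,3-bis(4-methoxybenzyl)succinic acid | OC(=O)[C@@H](Cc1ccc(OC)cc1)[C@@H](Cc1ccc(OC)cc1)C(=O)O | intermediate
5 | 2-chloro-4-methoxyphenol | COc1ccc(O)c(Cl)c1 | starting material
6 | 2-bromo-6-chloro-4-methoxyphenol | COc1cc(Cl)c(O)c(Br)c1 | intermediate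
7 | (2-bromo-6-chloro-4-methoxyphenoxy)trimethylsilane | COc1cc(Cl)c(O[Si](C)(C)C)c(Br)c1 | intermediate
8 | [3-chloro-5-methoxy-2-(trimethylsilyloxy)phenyl]lithium | COc1cc(Cl)c(O[Si](C)(C)C)c([Li])c1 | intermediate (not isolated)
9 | lithium 2-chloro-4-methoxy-6-(trimethylsilyl)phenoxide | COc1cc(Cl)c([O-])c([Si](C)(C)C)c1.[Li+] | intermediate (not isolated)
10 | 2-chloro-4-methoxy-6-(trimethylsilyl)phenyl trifluoromethanesulfonate | COc1cc(Cl)c(OS(=O)(=O)C(F)(F)F)c([Si](C)(C)C)c1 | intermediate
11 | 3-chloro-5-methoxybenzyne | COC1=CC#CC(Cl)=C1 | intermediate (not isolated)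
12 | (2R*,3S*)-4-(2-chloro-6-hydroxy-4-methoxyphenyl)-2,3-bis(4-methoxybenzyl)-4-oxobutanoic acid (racemic, one enantiomer drawn) | O=C(c1c(Cl)cc(OC)cc1O)[C@@H](Cc1ccc(OC)cc1)[C@@H](Cc1ccc(OC)cc1)C(=O)O | intermediate (not isolated)
13 | meso-1,4-bis(2-chloro-6-hydroxy-4-methoxyphenyl)-2,3-bis(4-methoxybenzyl)butane-1,4-dione | O=C(c1c(Cl)cc(OC)cc1O)[C@@H](Cc1ccc(OC)cc1)[C@@H](Cc1ccc(OC)cc1)C(=O)c1c(Cl)cc(OC)cc1O | intermediate
14 | meso-1,4-bis(2-hydroxy-4-methoxyphenyl)-2,3-bis(4-methoxybenzyl)butane-1,4-dione | O=C(c1ccc(OC)cc1O)[C@@H](Cc1ccc(OC)cc1)[C@@H](Cc1ccc(OC)cc1)C(=O)c1ccc(OC)cc1O | intermediate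
15 | meso-1,4-bis(2,4-dihydroxyphenyl)-2,3-bis(4-hydroxybenzyl)butane-1,4-dione | O=C(c1ccc(O)cc1O)[C@@H](Cc1ccc(O)cc1)[C@@H](Cc1ccc(O)cc1)C(=O)c1ccc(O)cc1O | target

Total step count: 9.
Longest linear sequence: 6 steps (1, 2, 3, 7, 8, 9; the arm 4, 5, 6, 7, 8, 9 is equally long).

**Steps most likely to fail**

**Step 7 (double aryne insertion).**
What may go wrong:
- Protonation of the aryl anion before acyl transfer, which stops the sequence at the aryl ester stage.
- Displacement of the aryloxide by the neighbouring carboxylate, with anhydride formation and loss of configuration.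
- Arylation of the liberated phenoxide by surplus aryne.
- Slow enolisation of the ketone at 125 °C.

The fallback sets out from diacid 4 and comes back at 14; it makes the aryl–carbonyl bonds by organolithium acylation.
- Activation of 4 with 1,1'-carbonyldiimidazole and reaction with N,O-dimethylhydroxylamine hydrochloride should give the bis-Weinreb amide meso-N1,N4-dimethoxy-N1,N4-dimethyl-2,3-bis(4-methoxybenzyl)butanediamide F1.
- 2,4-Dimethoxyphenyllithium F2, made from 1-bromo-2,4-dimethoxybenzene and n-BuLi in THF at −78 °C, adds once to each amide because the chelated tetrahedral adducts persist until the quench. This gives meso-1,4-bis(2,4-dimethoxyphenyl)-2,3-bis(4-methoxybenzyl)butane-1,4-dione F3.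
- BCl3 in CH2Cl2 (−78 to 0 °C) then cleaves only the two methyl ethers ortho to the carbonyl groups, through the six-membered boron chelate, and delivers 14.

**Step 2 (bis-benzyloxycarbonylation).**
What may go wrong:
- β-Hydride elimination and re-addition that moves the double bond into conjugation with an anisyl ring.
- Z-to-E isomerisation before carbonylation, which erodes the meso content.
- Sluggish insertion of the internal alkene.

The fallback sets out from Z-alkene 2 and comes back at diacid 4; it keeps the logic of a suprafacial addition to the Z-alkene but uses no palladium.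
- Dichloroketene F4, made in the flask from trichloroacetyl chloride and Zn–Cu couple (POCl3, Et2O), undergoes a stereospecific [2+2] cycloaddition to give cis-2,2-dichloro-3,4-bis(4-methoxybenzyl)cyclobutan-1-one F5.
- Zinc in acetic acid removes both chlorines and gives cis-2,3-bis(4-methoxybenzyl)cyclobutan-1-one F6.
- Kinetic deprotonation at the ring methylene with lithium diisopropylamide and trapping with Me3SiCl (THF, −78 °C) gives [cis-3,4-bis(4-methoxybenzyl)cyclobut-1-en-1-yl]oxytrimethylsilane F7.
- Ozonolysis at −78 °C with Me2S work-up opens the ring to (2R*,3S*)-2,3-bis(4-methoxybenzyl)-4-oxobutanoic acid F8.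
- Pinnick oxidation (NaClO2, NaH2PO4, 2-methylbut-2-ene) of F8 gives 4, the cis ring relationship becoming the meso relationship.

**Step 9 (ether cleavage).**
What may go wrong:
- Acid-induced cyclodehydration of the 1,4-diketone towards a furan.
- Epimerisation through Lewis-acid-promoted enolisation.
- Incomplete cleavage of the ethers para to the carbonyl groups.

The fallback sets out from 13 and comes back at target 15; it inverts the last two operations, so the ethers are cleaved while each carbonyl is still flanked by chlorine and oxygen.
- BBr3 on 13 gives meso-1,4-bis(2-chloro-4,6-dihydroxyphenyl)-2,3-bis(4-hydroxybenzyl)butane-1,4-dione F9.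
- In this series the aryl rings are twisted out of the carbonyl planes, and a 2,5-diarylfuran bearing two doubly ortho-substituted aryl groups beside the benzyl groups would be severely crowded. Cyclodehydration should therefore be slower.
- Hydrodechlorination (H2, Pd/C, Et3N, MeOH, rt) as the last, nearly neutral step then gives 15.

**Further compounds**
F1 | step 7 | meso-N1,N4-dimethoxy-N1,N4-dimethyl-2,3-bis(4-methoxybenzyl)butanediamide | CON(C)C(=O)[C@@H](Cc1ccc(OC)cc1)[C@@H](Cc1ccc(OC)cc1)C(=O)N(C)OC
F2 | step 7 | 2,4-dimethoxyphenyllithium | [Li]c1ccc(OC)cc1OC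
F3 | step 7 | meso-1,4-bis(2,4-dimethoxyphenyl)-2,3-bis(4-methoxybenzyl)butane-1,4-dione | COc1ccc(C(=O)[C@@H](Cc2ccc(OC)cc2)[C@@H](Cc2ccc(OC)cc2)C(=O)c2ccc(OC)cc2OC)c(OC)c1
F4 | step 2 | dichloroketene | ClC(Cl)=C=O
F5 | step 2 | cis-2,2-dichloro-3,4-bis(4-methoxybenzyl)cyclobutan-1-one (racemic) | O=C1C(Cl)(Cl)[C@H](Cc2ccc(OC)cc2)[C@@H]1Cc1ccc(OC)cc1
F6 | step 2 | cis-2,3-bis(4-methoxybenzyl)cyclobutan-1-one (racemic) | O=C1C[C@H](Cc2ccc(OC)cc2)[C@@H]1Cc1ccc(OC)cc1
F7 | step 2 | [cis-3,4-bis(4-methoxybenzyl)cyclobut-1-en-1-yl]oxytrimethylsilane (racemic) | C[Si](C)(C)OC1=C[C@H](Cc2ccc(OC)cc2)[C@@H]1Cc1ccc(OC)cc1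
F8 | step 2 | (2R*,3S*)-2,3-bis(4-methoxybenzyl)-4-oxobutanoic acid (racemic) | O=C[C@@H](Cc1ccc(OC)cc1)[C@@H](Cc1ccc(OC)cc1)C(=O)O
F9 | step 9 | meso-1,4-bis(2-chloro-4,6-dihydroxyphenyl)-2,3-bis(4-hydroxybenzyl)butane-1,4-dione | O=C(c1c(Cl)cc(O)cc1O)[C@@H](Cc1ccc(O)cc1)[C@@H](Cc1ccc(O)cc1)C(=O)c1c(Cl)cc(O)cc1O
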